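## Retrosynthetic overview

1. Kanzonol Y (13) ⇐ its tris-MOM ether 12 by global acetal cleavage.
2. 12 ⇐ chalcone 7 by a one-pot conjugate reduction / enantioselective α-hydroxylation under chiral phosphine-oxide Lewis-base catalysis; this sets the only stereocentre, C2 (R).
3. 7 ⇐ dibromochalcone 5 by twofold Suzuki–Miyaura prenylation; 5 ⇐ 3 by tris-MOM protection.
4. 3 ⇐ ketone 1 + aldehyde 2 by Claisen–Schmidt condensation.
5. No ring is formed: ring A (resorcinol ketone) and ring B (phenol) come intact from 1 and 2.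

Assumption: 1-(5-bromo-2,4-dihydroxyphenyl)ethan-1-one (1) is taken as a catalogue compound.
Assumption: the catalyst in step 4 is used as the enantiomer that gives Re-face oxygen delivery; the first run shows which one this is.

## Route

Step 1
Reactants: 1 1-(5-bromo-2,4-dihydroxyphenyl)ethan-1-one; 2 3-bromo-4-hydroxybenzaldehyde
Product: 3 (E)-1-(5-bromo-2,4-dihydroxyphenyl)-3-(3-bromo-4-hydroxyphenyl)prop-2-en-1-one
Conditions: KOH (50% aq, 10 equiv), EtOH, rt, 48 h; then 2 M HCl, 0 °C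
Reagents that add atoms: none
Why: Claisen–Schmidt aldol condensation, in which the enolate of 1 adds to 2 and E1cB dehydration gives the thermodynamic (E)-enone; unprotected hydroxychalcones of this kind form under concentrated KOH, and no prenyl group is yet present.

Step 2
Reactants: 3 (E)-1-(5-bromo-2,4-dihydroxyphenyl)-3-(3-bromo-4-hydroxyphenyl)prop-2-en-1-one; 4 chloromethyl methyl ether
Product: 5 (E)-1-[5-bromo-2,4-bis(methoxymethoxy)phenyl]-3-[3-bromo-4-(methoxymethoxy)phenyl]prop-2-en-1-one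
Conditions: NaH (3.6 equiv), MOMCl (3.6 equiv), DMF, 0 °C → rt
Reagents that add atoms: chloromethyl methyl ether (MOMCl), COCCl
Why: Williamson-type O-alkylation of the three phenoxides by the reactive α-chloro ether; excess NaH keeps any flavanone in equilibrium with the open chalcone phenoxide, so the chelated 2'-OH is capped as well.

Step 3
Reactants: 5 (E)-1-[5-bromo-2,4-bis(methoxymethoxy)phenyl]-3-[3-bromo-4-(methoxymethoxy)phenyl]prop-2-en-1-one; 6 4,4,5,5-tetramethyl-2-(3-methylbut-2-en-1-yl)-1,3,2-dioxaborolane (prenylboronic acid pinacol ester)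
Product: 7 (E)-1-[2,4-bis(methoxymethoxy)-5-(3-methylbut-2-en-1-yl)phenyl]-3-[4-(methoxymethoxy)-3-(3-methylbut-2-en-1-yl)phenyl]prop-2-en-1-one
Conditions: 6 (3 equiv), Pd(dppf)Cl2 (8 mol %), K3PO4 (2 M aq, 6 equiv), THF, 70 °C, 12 h
Reagents that add atoms: prenylboronic acid pinacol ester, CC(C)=CCB1OC(C)(C)C(C)(C)O1
Why: Twofold Suzuki–Miyaura coupling of the two aryl bromides with an allylic boronate, the wide-bite-angle dppf ligand on the divalent palladium precatalyst favouring transfer at the α-carbon (linear prenyl arene), while the enone and MOM acetals are inert.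

Step 4
Reactants: 7 (E)-1-[2,4-bis(methoxymethoxy)-5-(3-methylbut-2-en-1-yl)phenyl]-3-[4-(methoxymethoxy)-3-(3-methylbut-2-en-1-yl)phenyl]prop-2-en-1-one; 8 trichlorosilane; 9 3-phenyl-2-(phenylsulfonyl)oxaziridine (racemic, donates one oxygen atom only)
Product: 12 (2R)-1-[2,4-bis(methoxymethoxy)-5-(3-methylbut-2-en-1-yl)phenyl]-2-hydroxy-3-[4-(methoxymethoxy)-3-(3-methylbut-2-en-1-yl)phenyl]propan-1-one, via Z-trichlorosilyl enolate 10 (not isolated), via α-trichlorosilyloxy ketone 11 (not isolated)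
Conditions: BINAP dioxide [2,2'-bis(diphenylphosphoryl)-1,1'-binaphthyl] (10 mol %, the enantiomer found to deliver (2R)-12), HSiCl3 (1.2 equiv), EtCN, −78 °C, 4 h; then 9 (1.6 equiv), −78 → −45 °C; sat. aq NaHCO3
Reagents that add atoms: 3-phenyl-2-(phenylsulfonyl)oxaziridine, O=S(=O)(N1OC1c1ccccc1)c1ccccc1
Why: Proposed new method: chiral Lewis-base-catalysed reductive α-hydroxylation, in which the bisphosphine dioxide activates HSiCl3 for 1,4-hydride delivery through a six-membered cyclic transition state on the s-cis enone to give the (Z)-trichlorosilyl enolate 10 as a catalyst-bound cationic hypervalent silicate, which is intercepted not by an aldehyde as in the known reaction but by the N-sulfonyloxaziridine (sulfonyl oxygen on silicon), so that oxygen goes to the unshielded Re face of the enolate α-carbon to set (R), silicon moving to the new oxygen (11) and being hydrolysed on work-up; the closest known reactions are the bisphosphine-dioxide/HSiCl3 enantioselective reductive aldol reaction of chalcones and the Davis oxaziridine hydroxylation of metal enolates, and neither reagent touches the prenyl alkenes at this temperature.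

Step 5
Reactants: 12 (2R)-1-[2,4-bis(methoxymethoxy)-5-(3-methylbut-2-en-1-yl)phenyl]-2-hydroxy-3-[4-(methoxymethoxy)-3-(3-methylbut-2-en-1-yl)phenyl]propan-1-one
Product: 13 Kanzonol Y, (2R)-1-[2,4-dihydroxy-5-(3-methylbut-2-en-1-yl)phenyl]-2-hydroxy-3-[4-hydroxy-3-(3-methylbut-2-en-1-yl)phenyl]propan-1-one
Conditions: HCl (1.25 M in MeOH), 40 °C, 2–3 h
Reagents that add atoms: none
Why: Acid-catalysed transacetalisation of the three MOM ethers to dimethoxymethane, mild enough that the o-prenylphenols do not cyclise to chromans and the α-ketol does not enolise, so the (R)-centre from step 4 is kept.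

## Compound list

1 | 1-(5-bromo-2,4-dihydroxyphenyl)ethan-1-one | CC(=O)c1cc(Br)c(O)cc1O | starting material
2 | 3-bromo-4-hydroxybenzaldehyde | O=Cc1ccc(O)c(Br)c1 | starting material
3 | (E)-1-(5-bromo-2,4-dihydroxyphenyl)-3-(3-bromo-4-hydroxyphenyl)prop-2-en-1-one | O=C(/C=C/c1ccc(O)c(Br)c1)c1cc(Br)c(O)cc1O | intermediate
4 | chloromethyl methyl ether | COCCl | starting material
5 | (E)-1-[5-bromo-2,4-bis(methoxymethoxy)phenyl]-3-[3-bromo-4-(methoxymethoxy)phenyl]prop-2-en-1-one | COCOc1ccc(/C=C/C(=O)c2cc(Br)c(OCOC)cc2OCOC)cc1Br | intermediate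
6 | 4,4,5,5-tetramethyl-2-(3-methylbut-2-en-1-yl)-1,3,2-dioxaborolane | CC(C)=CCB1OC(C)(C)C(C)(C)O1 | starting material
7 | (E)-1-[2,4-bis(methoxymethoxy)-5-(3-methylbut-2-en-1-yl)phenyl]-3-[4-(methoxymethoxy)-3-(3-methylbut-2-en-1-yl)phenyl]prop-2-en-1-one | COCOc1ccc(/C=C/C(=O)c2cc(CC=C(C)C)c(OCOC)cc2OCOC)cc1CC=C(C)C | intermediate
8 | trichlorosilane | Cl[SiH](Cl)Cl | starting material
9 | 3-phenyl-2-(phenylsulfonyl)oxaziridine (racemic) | O=S(=O)(N1OC1c1ccccc1)c1ccccc1 | starting material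
10 | (Z)-trichlorosilyl enolate: trichloro{[(1Z)-1-[2,4-bis(methoxymethoxy)-5-(3-methylbut-2-en-1-yl)phenyl]-3-[4-(methoxymethoxy)-3-(3-methylbut-2-en-1-yl)phenyl]prop-1-en-1-yl]oxy}silane | Cl[Si](Cl)(Cl)O/C(=C\Cc1ccc(OCOC)c(CC=C(C)C)c1)c1cc(CC=C(C)C)c(OCOC)cc1OCOC | intermediate
11 | (2R)-1-[2,4-bis(methoxymethoxy)-5-(3-methylbut-2-en-1-yl)phenyl]-3-[4-(methoxymethoxy)-3-(3-methylbut-2-en-1-yl)phenyl]-2-[(trichlorosilyl)oxy]propan-1-one | CC(C)=CCc1cc(C[C@@H](O[Si](Cl)(Cl)Cl)C(=O)c2cc(CC=C(C)C)c(OCOC)cc2OCOC)ccc1OCOC | intermediate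
12 | (2R)-1-[2,4-bis(methoxymethoxy)-5-(3-methylbut-2-en-1-yl)phenyl]-2-hydroxy-3-[4-(methoxymethoxy)-3-(3-methylbut-2-en-1-yl)phenyl]propan-1-one | CC(C)=CCc1cc(C[C@@H](O)C(=O)c2cc(CC=C(C)C)c(OCOC)cc2OCOC)ccc1OCOC | intermediate
13 | Kanzonol Y, (2R)-1-[2,4-dihydroxy-5-(3-methylbut-2-en-1-yl)phenyl]-2-hydroxy-3-[4-hydroxy-3-(3-methylbut-2-en-1-yl)phenyl]propan-1-one | CC(C)=CCc1cc(C[C@@H](O)C(=O)c2cc(CC=C(C)C)c(O)cc2O)ccc1O | target

## Step count and risks

Total steps: 5. Longest linear sequence: 5 (steps 1–5; the two aromatic pieces are joined in step 1).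

Steps most likely to fail:

**Step 4 (proposed new reaction).** Risks are low ee in the oxygen transfer, Mannich trapping of enolate 10 by the sulfonylimine by-product, chlorosilane attack on the 2'-MOM acetal, and over-reduction of the ketone. The fallback uses known chemistry, sets out from 7 and comes back at 12.
- Juliá–Colonna epoxidation of 7 (poly-L-leucine, urea–H2O2, DBU, THF, rt) is a nucleophilic epoxidation that ignores the prenyl alkenes. It gives [2,4-bis(methoxymethoxy)-5-(3-methylbut-2-en-1-yl)phenyl]{(2R,3S)-3-[4-(methoxymethoxy)-3-(3-methylbut-2-en-1-yl)phenyl]oxiran-2-yl}methanone F4.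
- LiBr/AcOH in THF at 0 °C opens the oxirane at the benzylic carbon. This gives (2S)-3-bromo-1-[2,4-bis(methoxymethoxy)-5-(3-methylbut-2-en-1-yl)phenyl]-2-hydroxy-3-[4-(methoxymethoxy)-3-(3-methylbut-2-en-1-yl)phenyl]propan-1-one F5 as a mixture of C3 epimers. The C2–O bond is untouched; the descriptor changes only because CHBr outranks the carbonyl.
- Bu3SnH/AIBN in toluene at 80 °C removes the benzylic bromine and gives 12.

**Step 3 (twofold prenyl Suzuki coupling).** Risks are γ-transfer giving reverse-prenyl (1,1-dimethylallyl) arenes, and incomplete coupling at the hindered, electron-rich bromide of ring A. The fallback sets out from 5 and comes back at 7.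
- Twofold Suzuki–Miyaura allylation with allylboronic acid pinacol ester (Pd(dppf)Cl2, K3PO4, THF/H2O, 70 °C) has no α/γ ambiguity. It gives (E)-1-[5-allyl-2,4-bis(methoxymethoxy)phenyl]-3-[3-allyl-4-(methoxymethoxy)phenyl]prop-2-en-1-one F3.
- Double cross-metathesis with 2-methyl-2-butene (second-generation Grubbs catalyst RuCl2(=CHPh)(H2IMes)(PCy3), CH2Cl2, 40 °C) turns both allyl groups into prenyl groups and gives 7. The electron-poor enone is a poor metathesis partner.

**Step 1 (unprotected Claisen–Schmidt condensation).** Risks are low conversion of the phenoxide-deactivated partners and flavanone formation on acidification. The fallback sets out from 1 and 2 and comes back at 5, bypassing 3.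
- Protect first: 1 with MOMCl/NaH/DMF gives 1-[5-bromo-2,4-bis(methoxymethoxy)phenyl]ethan-1-one F1.
- 2 with MOMCl/i-Pr2NEt/CH2Cl2 gives 3-bromo-4-(methoxymethoxy)benzaldehyde F2.
- Condensing F1 with F2 (KOH, EtOH/H2O, rt) gives 5 directly.

## Further compounds

F1 | step 1 | 1-[5-bromo-2,4-bis(methoxymethoxy)phenyl]ethan-1-one | CC(=O)c1cc(Br)c(OCOC)cc1OCOC
F2 | step 1 | 3-bromo-4-(methoxymethoxy)benzaldehyde | COCOc1ccc(C=O)cc1Br
F3 | step 3 | (E)-1-[5-allyl-2,4-bis(methoxymethoxy)phenyl]-3-[3-allyl-4-(methoxymethoxy)phenyl]prop-2-en-1-one | COCOc1ccc(/C=C/C(=O)c2cc(CC=C)c(OCOC)cc2OCOC)cc1CC=C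
F4 | step 4 | [2,4-bis(methoxymethoxy)-5-(3-methylbut-2-en-1-yl)phenyl]{(2R,3S)-3-[4-(methoxymethoxy)-3-(3-methylbut-2-en-1-yl)phenyl]oxiran-2-yl}methanone | O=C(c1cc(CC=C(C)C)c(OCOC)cc1OCOC)[C@@H]2O[C@H]2c3ccc(OCOC)c(CC=C(C)C)c3
F5 | step 4 | (2S)-3-bromo-1-[2,4-bis(methoxymethoxy)-5-(3-methylbut-2-en-1-yl)phenyl]-2-hydroxy-3-[4-(methoxymethoxy)-3-(3-methylbut-2-en-1-yl)phenyl]propan-1-one (C3 epimers) | O=C(c1cc(CC=C(C)C)c(OCOC)cc1OCOC)[C@H](O)C(Br)c1ccc(OCOC)c(CC=C(C)C)c1
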